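Ring locants: C1 carries the tetraene, C2 is the ring =CH, C3 the quaternary carbon, C4 the carbinol carbon, C5 and C6 the CH2 groups. Each cyclohexene ring is cut at C1=C2 and at C4–C5, a [3+3] split. The key step exploits quaternary C3: the CHO (C2) and CO2Me (C4) that flank it in an acyclic formyl ester cannot enolise and form a pure 1,3-dielectrophile. A 2-phosphonoglutaric acid derivative supplies C1–C6–C5 as 1,3-dinucleophile. In one flask, Horner–Wadsworth–Emmons olefination and Dieckmann closure build the ring. The precursor is two open chains. Reagent-controlled reduction, epoxidation and homocoupling of two ring enynes finish the twofold-symmetric target.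

Key step: step 5

Remark on the chemistry: the ligand enantiomer in step 2 is taken to be the one that reduces the pro-R ester of 3, and phosphonate 8 is used as the racemate because its stereocentre is lost in step 5.

Step 1
Reactants: 1 dimethyl methylmalonate; 2 5-bromo-2-methylpent-2-ene
Product: 3 dimethyl 2-methyl-2-(4-methylpent-3-en-1-yl)propanedioate
Conditions: NaH, THF–DMF, 0 → 60 °C
Reagents that add atoms: none
Why: Malonic ester alkylation: the sodium enolate of 1 displaces bromide from the primary homoallylic bromide 2 in an SN2 reaction and creates the fully substituted, still prochiral carbon that becomes ring C3.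

Step 2
Reactants: 3 dimethyl 2-methyl-2-(4-methylpent-3-en-1-yl)propanedioate
Product: 4 methyl (2S)-2-(hydroxymethyl)-2,6-dimethylhept-5-enoate
Conditions: Et2Zn (10 mol %), chiral tetradentate pipecolinol-derived aminophenol ligand (5 mol %), MeSiH(OEt)2 (2.5 equiv), toluene, 0 °C; then 1 M aq. HCl, THF, 0 °C
Reagents that add atoms: none
Why: Zinc-catalysed desymmetrising hydrosilylation of a 2,2-disubstituted malonic ester: the chiral dinuclear zinc pocket holds both carbonyl groups, tells CH3 from the longer chain and passes hydride twice to the pro-R ester only, which sets the quaternary stereocentre as S while the isolated alkene is inert to zinc hydride.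

Step 3
Reactants: 4 methyl (2S)-2-(hydroxymethyl)-2,6-dimethylhept-5-enoate
Product: 5 methyl (2S)-2-formyl-2,6-dimethylhept-5-enoate
Conditions: Dess–Martin periodinane, CH2Cl2, 0 → 23 °C
Reagents that add atoms: none
Why: Dess–Martin oxidation of the neopentyl primary alcohol stops at the aldehyde under neutral conditions, and the stereocentre cannot epimerise because it bears no hydrogen.

Step 4
Reactants: 6 diethyl {2-[methoxy(methyl)amino]-2-oxoethyl}phosphonate (1.5 equiv); 7 methyl acrylate
Product: 8 methyl 4-(diethoxyphosphoryl)-5-[methoxy(methyl)amino]-5-oxopentanoate (racemic)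
Conditions: KOt-Bu (10 mol %), THF, 0 °C
Reagents that add atoms: none
Why: Base-catalysed Michael addition of the doubly stabilised phosphonate carbanion to the acrylate joins future C1 to the C6–C5 unit, an excess of 6 holds back a second addition, and the new stereocentre needs no control because it becomes sp2 in step 5.

Step 5
Reactants: 5 methyl (2S)-2-formyl-2,6-dimethylhept-5-enoate; 8 methyl 4-(diethoxyphosphoryl)-5-[methoxy(methyl)amino]-5-oxopentanoate
Product: 10 methyl (5S)-3-[methoxy(methyl)carbamoyl]-5-methyl-5-(4-methylpent-3-en-1-yl)-6-oxocyclohex-3-ene-1-carboxylate (C1 epimers and enol form), via acyclic E-enamide diester 9 (not isolated)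
Conditions: 8, NaH (1.05 equiv), THF, 0 °C; add 5, 0 → 23 °C; then KOt-Bu (1.5 equiv), 0 → 23 °C, same flask without work-up; AcOH quench
Reagents that add atoms: none
Why: The sodium salt of 8 adds through its phosphonate carbon (future C1) to the only aldehyde of 5 (future C2), syn-elimination of diethyl phosphate from the oxaphosphetane gives 9, and KOt-Bu then forms the ester enolate at future C5, which acylates the neopentyl CO2Me (future C4) and expels methoxide, so that C1=C2 and C4–C5 arise in one flask. The closest known reaction types are the Horner–Wadsworth–Emmons olefination of alpha-quaternary aldehydes and the Dieckmann condensation, run here as a tandem [3+3] annulation. The single ring is closed in a 6-(enolexo)-exo-trig mode, and deprotonation of the beta-keto ester 10 pulls the equilibrium to the ring. No lasting stereocentre is created: C3 is carried over from 5 untouched because it bears no acidic hydrogen, and the ester-bearing C5 is a labile centre that step 6 erases. The step needs E geometry in 9 (C3 cis to the CH2CH2CO2Me arm), which the preference of the bulky quaternary substituent to lie trans to the carboxamide in the olefination should secure, and only this isomer can reach the ring. Chemoselectivity follows from acidity and reach: one equivalent of NaH touches only the phosphonate CH, the enolate formed later finds the ester on C3 as the only carbonyl within a six-membered transition state, and quaternary C3 rules out enolisation or migration of the new double bond.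

Step 6
Reactants: 10 methyl (5S)-3-[methoxy(methyl)carbamoyl]-5-methyl-5-(4-methylpent-3-en-1-yl)-6-oxocyclohex-3-ene-1-carboxylate
Product: 11 (3S)-N-methoxy-N,3-dimethyl-3-(4-methylpent-3-en-1-yl)-4-oxocyclohex-1-ene-1-carboxamide
Conditions: LiCl (3 equiv), H2O (2 equiv), DMSO, 130 °C
Reagents that add atoms: none
Why: Krapcho dealkoxycarbonylation: chloride removes the methyl group of the beta-keto ester only, the beta-keto carboxylate loses CO2 and water protonates C5, while the Weinreb amide, both alkenes and the non-enolisable C3 stay untouched.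

Step 7
Reactants: 11 (3S)-N-methoxy-N,3-dimethyl-3-(4-methylpent-3-en-1-yl)-4-oxocyclohex-1-ene-1-carboxamide
Product: 12 (3S,4S)-4-hydroxy-N-methoxy-N,3-dimethyl-3-(4-methylpent-3-en-1-yl)cyclohex-1-ene-1-carboxamide
Conditions: (R)-2-methyl-CBS-oxazaborolidine (20 mol %), catecholborane (2 equiv), toluene, −60 → −20 °C; MeOH, then aq. NaOH wash
Reagents that add atoms: none
Why: Corey–Bakshi–Shibata reduction: the (R)-oxazaborolidine binds the ketone oxygen on the lone pair next to the small C5H2 side, away from quaternary C3, and directs hydride to one face regardless of which C3 substituent is axial, which sets C4 as S (OH cis to the C3 methyl group), and catecholborane spares the trisubstituted alkene and the amide.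

Step 8
Reactants: 12 (3S,4S)-4-hydroxy-N-methoxy-N,3-dimethyl-3-(4-methylpent-3-en-1-yl)cyclohex-1-ene-1-carboxamide
Product: 13 (3S,4S)-3-{2-[(2R)-3,3-dimethyloxiran-2-yl]ethyl}-4-hydroxy-N-methoxy-N,3-dimethylcyclohex-1-ene-1-carboxamide
Conditions: 1,2:4,5-di-O-isopropylidene-β-D-erythro-hexo-2,3-diulo-2,6-pyranose (30 mol %), KHSO5 (as 2KHSO5·KHSO4·K2SO4), K2CO3, Na2B4O7 buffer, Bu4NHSO4, MeCN–CH2(OMe)2–H2O, 0 °C
Reagents that add atoms: potassium peroxymonosulfate KHSO5, [K+].[O-]S(=O)(=O)OO
Why: Shi asymmetric epoxidation: the dioxirane from the D-fructose-derived ketone attacks the electron-rich side-chain alkene through the spiro transition state to give the (R)-epoxide under reagent control, while the ring alkene is deactivated by the carboxamide and shielded by C3, and the basic buffer keeps the C4 hydroxyl from opening the epoxide.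

Step 9
Reactants: 13 (3S,4S)-3-{2-[(2R)-3,3-dimethyloxiran-2-yl]ethyl}-4-hydroxy-N-methoxy-N,3-dimethylcyclohex-1-ene-1-carboxamide
Product: 15 (1S,2S)-2-{2-[(2R)-3,3-dimethyloxiran-2-yl]ethyl}-4-ethynyl-2-methylcyclohex-3-en-1-ol, via ring enal 14 (not isolated)
Conditions: i-Bu2AlH (2.3 equiv), CH2Cl2, −78 °C; then MeOH, K2CO3, dimethyl (1-diazo-2-oxopropyl)phosphonate, −78 → 23 °C, same flask
Reagents that add atoms: dimethyl (1-diazo-2-oxopropyl)phosphonate, CC(=O)C(=[N+]=[N-])P(=O)(OC)OC
Why: Reduction of the Weinreb amide stops at the chelated aluminium hemiaminal, which collapses to enal 14 on addition of methanol, and the Ohira–Bestmann variant of the Seyferth–Gilbert homologation then turns CHO into C≡CH under mild carbonate base that leaves epoxide, alcohol and all stereocentres alone.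

Step 10
Reactants: 15 (1S,2S)-2-{2-[(2R)-3,3-dimethyloxiran-2-yl]ethyl}-4-ethynyl-2-methylcyclohex-3-en-1-ol (two molecules)
Product: 18 (1S,1'S,2S,2'S)-4,4'-[(1E,3E)-buta-1,3-diene-1,4-diyl]bis(2-{2-[(2R)-3,3-dimethyloxiran-2-yl]ethyl}-2-methylcyclohex-3-en-1-ol) (CNP0229121.5), via dienylzirconocene chloride 16 (not isolated), via dienylcopper 17 (not isolated)
Conditions: Cp2Zr(H)Cl (2.3 equiv per 15), THF, 0 → 23 °C, dark; then CuCl (1.1 equiv), 0 → 40 °C; aq. NH4Cl–NH3
Reagents that add atoms: none
Why: Syn hydrozirconation of the terminal alkyne places zirconium at the terminus with E geometry, and transmetalation to monovalent copper followed by reductive dimerisation of the alkenylcopper keeps that geometry (hydrozirconation–copper homocoupling), so both new disubstituted double bonds are E, and pairing of two like enantiomers gives the twofold-symmetric product while any minor enantiomer ends mostly in a separable diastereomer.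

Compound list
1 | dimethyl methylmalonate | COC(=O)C(C)C(=O)OC | starting material
2 | 5-bromo-2-methylpent-2-ene | CC(C)=CCCBr | starting material
3 | dimethyl 2-methyl-2-(4-methylpent-3-en-1-yl)propanedioate | CC(C)=CCCC(C)(C(=O)OC)C(=O)OC | intermediate
4 | methyl (2S)-2-(hydroxymethyl)-2,6-dimethylhept-5-enoate | CC(C)=CCC[C@@](C)(CO)C(=O)OC | intermediate
5 | methyl (2S)-2-formyl-2,6-dimethylhept-5-enoate | CC(C)=CCC[C@@](C)(C=O)C(=O)OC | intermediate
6 | diethyl {2-[methoxy(methyl)amino]-2-oxoethyl}phosphonate | CCOP(=O)(CC(=O)N(C)OC)OCC | starting material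
7 | methyl acrylate | C=CC(=O)OC | starting material
8 | methyl 4-(diethoxyphosphoryl)-5-[methoxy(methyl)amino]-5-oxopentanoate (racemic) | COC(=O)CCC(C(=O)N(C)OC)P(=O)(OCC)OCC | intermediate
9 | dimethyl (2S,3E)-4-[methoxy(methyl)carbamoyl]-2-methyl-2-(4-methylpent-3-en-1-yl)hept-3-enedioate | CC(C)=CCC[C@@](C)(/C=C(\CCC(=O)OC)C(=O)N(C)OC)C(=O)OC | intermediate
10 | methyl (5S)-3-[methoxy(methyl)carbamoyl]-5-methyl-5-(4-methylpent-3-en-1-yl)-6-oxocyclohex-3-ene-1-carboxylate | CC(C)=CCC[C@@]1(C)C=C(C(=O)N(C)OC)CC(C(=O)OC)C1=O | intermediate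
11 | (3S)-N-methoxy-N,3-dimethyl-3-(4-methylpent-3-en-1-yl)-4-oxocyclohex-1-ene-1-carboxamide | CC(C)=CCC[C@@]1(C)C=C(C(=O)N(C)OC)CCC1=O | intermediate
12 | (3S,4S)-4-hydroxy-N-methoxy-N,3-dimethyl-3-(4-methylpent-3-en-1-yl)cyclohex-1-ene-1-carboxamide | CC(C)=CCC[C@@]1(C)C=C(C(=O)N(C)OC)CC[C@@H]1O | intermediate
13 | (3S,4S)-3-{2-[(2R)-3,3-dimethyloxiran-2-yl]ethyl}-4-hydroxy-N-methoxy-N,3-dimethylcyclohex-1-ene-1-carboxamide | CC1(C)O[C@@H]1CC[C@@]1(C)C=C(C(=O)N(C)OC)CC[C@@H]1O | intermediate
14 | (3S,4S)-3-{2-[(2R)-3,3-dimethyloxiran-2-yl]ethyl}-4-hydroxy-3-methylcyclohex-1-ene-1-carbaldehyde | CC1(C)O[C@@H]1CC[C@@]1(C)C=C(C=O)CC[C@@H]1O | intermediate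
15 | (1S,2S)-2-{2-[(2R)-3,3-dimethyloxiran-2-yl]ethyl}-4-ethynyl-2-methylcyclohex-3-en-1-ol | CC1(C)O[C@@H]1CC[C@@]1(C)C=C(C#C)CC[C@@H]1O | intermediate
16 | (E)-dienylzirconocene chloride of 15, hydroxyl held as its zirconocene chloride alkoxide | CC1(C)O[C@@H]1CC[C@@]1(C)C=C(/C=C/[Zr](Cl)(C2C=CC=C2)C2C=CC=C2)CC[C@@H]1O[Zr](Cl)(C1C=CC=C1)C1C=CC=C1 | intermediate
17 | (E)-dienylcopper from 16 | CC1(C)O[C@@H]1CC[C@@]1(C)C=C(/C=C/[Cu])CC[C@@H]1O[Zr](Cl)(C1C=CC=C1)C1C=CC=C1 | intermediate
18 | (1S,1'S,2S,2'S)-4,4'-[(1E,3E)-buta-1,3-diene-1,4-diyl]bis(2-{2-[(2R)-3,3-dimethyloxiran-2-yl]ethyl}-2-methylcyclohex-3-en-1-ol) | CC1(C)O[C@@H]1CC[C@@]1(C)C=C(/C=C/C=C/C2=C[C@](C)(CC[C@H]3OC3(C)C)[C@@H](O)CC2)CC[C@@H]1O | target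

Total step count: 10. Longest linear sequence: 9 steps (steps 1, 2, 3, 5, 6, 7, 8, 9, 10).

Steps most likely to fail

Step 5. The olefination of the hindered aldehyde by an alpha-branched phosphonate may lose its alkene geometry. The adduct alkoxide may also fragment by formyl transfer before it eliminates. A chain with the wrong geometry cannot close.
- The fallback sets out from 4 and returns at 10. It inverts the order of the two bond formations, so that the ring itself enforces the geometry.
- Ester 4 is saponified (LiOH, THF–H2O) to the hydroxy acid F1, which TsCl in pyridine closes to the beta-lactone F2.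
- The dianion of 8 (NaH, then LiN(i-Pr)2, THF, −78 °C) is C-acylated at its ester enolate carbon by the strained lactone carbonyl. This gives the hydroxymethyl beta-keto ester F3.
- TEMPO/PhI(OAc)2 oxidises the primary alcohol to the keto aldehyde F4.
- An intramolecular Horner–Wadsworth–Emmons reaction (LiCl, DBU, MeCN) closes the ring to 10.

Step 9. The conjugated amide may be over-reduced. Methanol may add in conjugate fashion during the diazophosphonate homologation of an enal. The neighbouring aluminium alkoxide may open the epoxide.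
- The fallback sets out from 13 and returns at 18. It avoids the alkyne altogether.
- Amide 13 is reduced with i-Bu2AlH and enal 14 is isolated.
- A boron–Wittig reaction with lithiated bis[(pinacolato)boryl]methane (lithium 2,2,6,6-tetramethylpiperidide, THF, −78 → 0 °C) gives the (E)-dienylboronate F5.
- Aerobic palladium-catalysed oxidative homocoupling (Pd(OAc)2, K2CO3, MeOH–THF, air) joins two molecules of F5 to 18.

Step 10. Zirconium hydride may reduce the epoxide, or the Lewis acidic zirconium and copper salts may help the C4 alkoxide to open it. The alkenyl metal may also be protonated instead of coupling.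
- The fallback sets out from 15 and returns at 18. It uses tin in place of zirconium.
- Palladium-catalysed syn hydrostannation (Bu3SnH, PdCl2(PPh3)2, THF, 0 °C) gives the (E)-dienylstannane F6, which tolerates the free hydroxyl and the epoxide and can be purified.
- CuCl in DMF at 23 °C then effects the stereoretentive oxidative homocoupling to 18.

Further compounds
F1 | step 5 | (2S)-2-(hydroxymethyl)-2,6-dimethylhept-5-enoic acid | CC(C)=CCC[C@@](C)(CO)C(=O)O
F2 | step 5 | (3S)-3-methyl-3-(4-methylpent-3-en-1-yl)oxetan-2-one | CC(C)=CCC[C@@]1(C)COC1=O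
F3 | step 5 | methyl 4-(diethoxyphosphoryl)-2-[(2S)-2-(hydroxymethyl)-2,6-dimethylhept-5-enoyl]-5-[methoxy(methyl)amino]-5-oxopentanoate | CC(C)=CCC[C@@](C)(CO)C(=O)C(C(=O)OC)CC(C(=O)N(C)OC)P(=O)(OCC)OCC
F4 | step 5 | methyl 4-(diethoxyphosphoryl)-2-[(2S)-2-formyl-2,6-dimethylhept-5-enoyl]-5-[methoxy(methyl)amino]-5-oxopentanoate | CC(C)=CCC[C@@](C)(C=O)C(=O)C(C(=O)OC)CC(C(=O)N(C)OC)P(=O)(OCC)OCC
F5 | step 9 | (1S,2S)-2-{2-[(2R)-3,3-dimethyloxiran-2-yl]ethyl}-2-methyl-4-[(E)-2-(4,4,5,5-tetramethyl-1,3,2-dioxaborolan-2-yl)ethenyl]cyclohex-3-en-1-ol | CC1(C)O[C@@H]1CC[C@@]1(C)C=C(/C=C/B2OC(C)(C)C(C)(C)O2)CC[C@@H]1O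
F6 | step 10 | (1S,2S)-2-{2-[(2R)-3,3-dimethyloxiran-2-yl]ethyl}-2-methyl-4-[(E)-2-(tributylstannyl)ethenyl]cyclohex-3-en-1-ol | CC1(C)O[C@@H]1CC[C@@]1(C)C=C(/C=C/[Sn](CCCC)(CCCC)CCCC)CC[C@@H]1O
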